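Watch one ratio in this flask: how fast E takes L against how fast E falls to D.

E 15 mM; Q 6.9 mM (held); time 40 h

    E → D (k1 = 1.9 × 10⁻⁵ s⁻¹)
    E ⇌ G (K2 = 1.5, k2 = 1.2 × 10⁻⁴ s⁻¹)
    Q ⇌ L, rate k3*(csat - [L]) (k3 = 8.1 × 10⁻⁴ s⁻¹, csat = 6.9 mM)
    2 L → L2 (k4 = 0.0015 L mol⁻¹ s⁻¹)
    E + L → E.L (k5 = 0.0019 L mol⁻¹ s⁻¹)
    L → J (k6 = 2.0 × 10⁻⁵ s⁻¹)

* E.L at 40 h, in percent of the E charged
* concentration of L in solution at 40 h, in percent of saturation

Reckon L first, as a small correction to saturation. The transfer coefficient is larger than the loss coefficient of the steps to J and L2 at saturation, so take the gap as that loss coefficient over the transfer coefficient, 5.02%, and set aside what E itself draws. That puts L at 95.2% of saturation, or 6.57 mM.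

Now call the share, or selectivity, the part of spent E that ends as E.L, which is the rate constant of E with L times L, over that same term plus the constant for D: 39.6%.

E and G exchange faster than E is spent, so hold E at 40.0% of the pool of E and G. By this reckoning the pool falls at 0.0453 h⁻¹, which gives a loss of 83.7% of the charge by 40 h. Multiply by the share to get 33.2%.

The forecast gave 33% and 95%, with the ground that “Gas transfer is far faster than the L-consuming steps”.

The flask gives 31.8% and 95.1%.

At 40.0 h this flask still holds 17.7% of the charge as E and G together. Now read the same flask at 4.0 d: the reckoned loss from the pool is then 98.7% of the charge, and the share turns that into 39.1%. That later reading holds E.L at 38.1%, with E down to 0.64%.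

(The constants come from no measurement; the run is a simulation.)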